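The retrosynthesis cuts C15–S of a thio-lactone first, then the two lactone bonds C13–C14 and C15–O together, giving ketene C13=C16=O (from spiro acid 18) and vinyl sulfoxide 20; then O9–C13, C11–C12, C9–O9, C9=C11, C6–O, C4–CH3, C3=C4, C10–CH3 and C10–C1, back to (R)-carvone.
Forward, ring B is the carvone ring; ring A is closed onto it by ring-closing metathesis (cis-fused) and finished by hydromethylation; ring B is oxygenated at C6; C9 becomes a spiro-epoxide, the chain is added and the tetrahydrofuran ring (spiro at C9) is closed; the lactone ring (spiro at C13) comes last.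
The enabling feature is that C13 is at once the α-carbon of the C16 carboxyl group and the carbon bearing ring oxygen O9, so acid 18 gives a ketene; its carboxyl oxygen is 1,3 to C13, so a two-carbon vinyl sulfoxide can bridge C13 and that oxygen by a [3,3] shift and ring closure.
Stereochemistry: C5 from (R)-carvone; C10 by methylation anti to the isopropenyl group; C6 by singlet-oxygen cycloaddition on the convex face; C8 by equilibration next to the C9 ketone; C9 by peracid attack on the convex face; C13 by chirality transfer from sulfur of 20, because C8 and C10 flank C9 almost as mirror images and the decalin cannot bias C13.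

Key step: step 15

Remark: labdane numbering is used (decalin C1–C10, side chain C11–C16, C17 on C8, C18/C19 on C4, C20 on C10); the SMILES places H5 and the C10 methyl on the same face, so the target is made as the cis-fused (5S,6S,8R,9R,10R,13R) isomer, and "convex face" means the face of ring B carrying H5 and C20.

Step 1
Reactants: 1 (R)-carvone; 2 4-iodobut-1-ene
Product: 3 (5R)-6-(but-3-en-1-yl)-2-methyl-5-(prop-1-en-2-yl)cyclohex-2-en-1-one (both C6 epimers)
Conditions: LiN(i-Pr)2 (LDA), THF, −78 °C; then 2, DMPU, −78 → −20 °C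
Reagents that add atoms: none
Why: Kinetic α′-deprotonation of the cross-conjugated enone and SN2 alkylation of the lithium dienolate by the primary iodide (enolate alkylation) should attach C1–C3 at the future C10; the new centre is re-enolised in step 2, so its configuration does not matter.

Step 2
Reactants: 3 (5R)-6-(but-3-en-1-yl)-2-methyl-5-(prop-1-en-2-yl)cyclohex-2-en-1-one
Product: 4 (5S,6R)-6-(but-3-en-1-yl)-2,6-dimethyl-5-(prop-1-en-2-yl)cyclohex-2-en-1-one
Conditions: LiN(i-Pr)2, THF, −78 °C; then MeI, −78 → 0 °C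
Reagents that add atoms: iodomethane (CI)
Why: Enolate alkylation of the fully substituted α′-enolate, in which iodomethane should approach anti to the neighbouring isopropenyl group (1,2-induction from the carvone stereocentre), so the C10 methyl ends trans to isopropenyl and the butenyl chain cis to it, as the cis ring fusion requires.

Step 3
Reactants: 4 (5S,6R)-6-(but-3-en-1-yl)-2,6-dimethyl-5-(prop-1-en-2-yl)cyclohex-2-en-1-one
Product: 5 (4aS,8aR)-2,5,8a-trimethyl-4a,7,8,8a-tetrahydronaphthalen-1(4H)-one
Conditions: second-generation Grubbs catalyst (5 mol%), CH2Cl2, 40 °C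
Reagents that add atoms: none
Why: Ring-closing metathesis of the monosubstituted and the 1,1-disubstituted alkene, held cis on adjacent ring carbons, should close ring A as a cyclohexene (C3=C4) with loss of ethene, the electron-poor enone alkene not taking part.

Step 4
Reactants: 5 (4aS,8aR)-2,5,8a-trimethyl-4a,7,8,8a-tetrahydronaphthalen-1(4H)-one
Product: 7 (4aS,8aR)-2,5,5,8a-tetramethyl-4a,5,6,7,8,8a-hexahydronaphthalen-1(4H)-one, via hydrazide 6 (not isolated)
Conditions: Fe(acac)3 (50 mol%), PhSiH3, formaldehyde N-(octylsulfonyl)hydrazone, THF/MeOH, 23 °C; then MeOH, 60 °C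
Reagents that add atoms: formaldehyde N-(octylsulfonyl)hydrazone (C=NNS(=O)(=O)CCCCCCCC)
Why: Markovnikov hydromethylation by metal-hydride hydrogen-atom transfer, in which the iron hydride should give H to C3 of the electron-rich ring-A alkene (not to the enone), the tertiary C4 radical adds to the C=N bond, and hydrazide 6 loses sulfinate and N2 on warming to leave the second methyl on C4 (no new stereocentre).

Step 5
Reactants: 7 (4aS,8aR)-2,5,5,8a-tetramethyl-4a,5,6,7,8,8a-hexahydronaphthalen-1(4H)-one
Product: 8 tert-butyl(dimethyl){[(4aS,8aR)-2,5,5,8a-tetramethyl-4a,5,6,7,8,8a-hexahydronaphthalen-1-yl]oxy}silane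
Conditions: TBSOTf, Et3N, CH2Cl2, 0 °C
Reagents that add atoms: tert-butyldimethylsilyl trifluoromethanesulfonate (CC(C)(C)[Si](C)(C)OS(=O)(=O)C(F)(F)F)
Why: Soft enolisation can remove only a γ-proton at C6 because the α′ carbon C10 is quaternary, so the linear silyl dienol ether (C9=C8–C7=C6) should form (silyl dienol ether formation).

Step 6
Reactants: 8 tert-butyl(dimethyl){[(4aS,8aR)-2,5,5,8a-tetramethyl-4a,5,6,7,8,8a-hexahydronaphthalen-1-yl]oxy}silane
Product: 10 (4S,4aS,8aR)-4-hydroxy-2,5,5,8a-tetramethyl-4a,5,6,7,8,8a-hexahydronaphthalen-1(4H)-one, via endoperoxide 9 (not isolated)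
Conditions: O2, visible light, tetraphenylporphyrin (cat.), CH2Cl2, −78 °C; then PPh3, −78 → 23 °C; then HF·pyridine, THF, 0 °C
Reagents that add atoms: dioxygen (O=O)
Why: [4+2] cycloaddition of singlet oxygen to the cisoid ring-B diene should take place on the convex face, the other face being covered by ring A with the quaternary C4 next to C6, so that reduction of endoperoxide 9 and loss of silicon give the γ-hydroxy enone with the C6–O bond cis to H5 (6S).

Step 7
Reactants: 10 (4S,4aS,8aR)-4-hydroxy-2,5,5,8a-tetramethyl-4a,5,6,7,8,8a-hexahydronaphthalen-1(4H)-one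
Product: 11 (2R,4S,4aS,8aR)-4-hydroxy-2,5,5,8a-tetramethyloctahydronaphthalen-1(2H)-one
Conditions: H2 (1 atm), Pd/C, EtOAc, 23 °C; then NaOMe (cat.), MeOH, 23 °C
Reagents that add atoms: none
Why: Heterogeneous hydrogenation of the enone C=C followed by base equilibration α to the C9 ketone should leave the C8 methyl equatorial and cis to the C10 methyl (its epimer would be 1,3-syn-axial to C1), so C8 is set under thermodynamic control, while C5 cannot epimerise because C6 is a carbinol carbon.

Step 8
Reactants: 11 (2R,4S,4aS,8aR)-4-hydroxy-2,5,5,8a-tetramethyloctahydronaphthalen-1(2H)-one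
Product: 12 (1S,3R,4aR,8aS)-3,4a,8,8-tetramethyl-4-methylidenedecahydronaphthalen-1-ol
Conditions: Ph3PCH3Br, KOt-Bu, toluene, 90 °C
Reagents that add atoms: methyltriphenylphosphonium bromide (C[P+](c1ccccc1)(c1ccccc1)c1ccccc1.[Br-])
Why: Wittig methylenation with an excess of the small unstabilised ylide at elevated temperature should convert the hindered ketone into the exocyclic alkene C9=C11, and reversible deprotonation at C8 is harmless because that centre already has its thermodynamic configuration.

Step 9
Reactants: 12 (1S,3R,4aR,8aS)-3,4a,8,8-tetramethyl-4-methylidenedecahydronaphthalen-1-ol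
Product: 13 (5S,6S,8R,9R,10R)-9,11-epoxy-12,13,14,15,16-pentanorlabdan-6-ol
Conditions: mCPBA, NaHCO3, CH2Cl2, 0 °C
Reagents that add atoms: 3-chloroperoxybenzoic acid (OOC(=O)c1cccc(Cl)c1)
Why: Prilezhaev epoxidation, in which the peracid should attack the exocyclic alkene on the convex (axial) face, anti to the axial C1 methylene of ring A that screens the other face, so that oxygen on C9 ends cis to the C10 methyl and C11 equatorial (9R), the opposite of what addition of a carbon nucleophile to ketone 11 would give.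

Step 10
Reactants: 13 (5S,6S,8R,9R,10R)-9,11-epoxy-12,13,14,15,16-pentanorlabdan-6-ol
Product: 14 (5S,6S,8R,9R,10R)-14,15-dinorlabd-13(16)-ene-6,9-diol
Conditions: CH2=CHCH2MgBr (3 equiv), CuI (10 mol%), THF, −30 → 0 °C
Reagents that add atoms: allylmagnesium bromide (C=CC[Mg]Br)
Why: Copper-catalysed SN2 opening of the 1,1-disubstituted epoxide at the primary carbon C11 by the allyl Grignard reagent leaves the C9–O bond untouched, so the configuration from step 9 is kept, one equivalent of reagent being spent on the C6 hydroxyl.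

Step 11
Reactants: 14 (5S,6S,8R,9R,10R)-14,15-dinorlabd-13(16)-ene-6,9-diol
Product: 15 (5S,6S,8R,9R,10R)-9-hydroxy-14,15-dinorlabd-13(16)-en-6-yl acetate
Conditions: Ac2O, pyridine, DMAP (cat.), CH2Cl2, 23 °C
Reagents that add atoms: acetic anhydride (CC(=O)OC(C)=O)
Why: DMAP-catalysed esterification should be selective for the secondary C6 hydroxyl, the tertiary C9 hydroxyl flanked by C8 and C10 being too hindered to react under these conditions.

Step 12
Reactants: 15 (5S,6S,8R,9R,10R)-9-hydroxy-14,15-dinorlabd-13(16)-en-6-yl acetate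
Product: 17 (5S,6S,8R,9R,10R)-9,13-epoxy-16-hydroxy-14,15-dinorlabdan-6-yl acetate (C13 epimers), via epoxide 16 (not isolated)
Conditions: mCPBA, NaHCO3, CH2Cl2, 23 °C; then CSA (10 mol%), CH2Cl2, 23 °C
Reagents that add atoms: 3-chloroperoxybenzoic acid (OOC(=O)c1cccc(Cl)c1)
Why: Epoxidation of the terminal alkene and acid-catalysed 5-exo-tet opening of epoxide 16 at C13 by the C9 hydroxyl (epoxy-alcohol cyclisation) should close the tetrahydrofuran ring with C9 unchanged, and the C13 epimer mixture is of no consequence because C13 becomes trigonal in step 15.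

Step 13
Reactants: 17 (5S,6S,8R,9R,10R)-9,13-epoxy-16-hydroxy-14,15-dinorlabdan-6-yl acetate
Product: 18 (5S,6S,8R,9R,10R)-6-acetoxy-9,13-epoxy-14,15-dinorlabdan-16-oic acid (C13 epimers)
Conditions: TEMPO (20 mol%), PhI(OAc)2, MeCN/H2O, 23 °C
Reagents that add atoms: water (O)
Why: Oxoammonium (TEMPO) oxidation of the primary alcohol through the aldehyde hydrate should give the acid, with acetate, ether and all other positions inert (alcohol-to-acid oxidation).

Step 14
Reactants: 19 menthyl 4-methylbenzenesulfinate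
Product: 20 1-(ethenylsulfinyl)-4-methylbenzene
Conditions: CH2=CHMgBr, toluene/THF, −20 → 0 °C
Reagents that add atoms: vinylmagnesium bromide (C=C[Mg]Br)
Why: Andersen sulfoxide synthesis, in which the Grignard reagent displaces menthoxide at sulfur with inversion, so the enantiopure sulfinate should give the enantiopure sulfoxide.

Step 15
Reactants: 18 (5S,6S,8R,9R,10R)-6-acetoxy-9,13-epoxy-14,15-dinorlabdan-16-oic acid; 20 1-(ethenylsulfinyl)-4-methylbenzene
Product: 25 (5S,6S,8R,9R,10R,13R)-6-acetoxy-9,13-epoxy-15-(4-methylphenylsulfanyl)labdan-16,15-olide (C15 epimers), via acid chloride 21 (not isolated), via ketene 22 (not isolated), via sulfonium enolate 23 (not isolated), via thionium carboxylate 24 (not isolated)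
Conditions: (COCl)2, DMF (cat.), CH2Cl2, 0 → 23 °C, then evaporation; 20 (1.5 equiv, the enantiomer that gives the 13R lactone), Et3N (slow addition), CH2Cl2, 0 → 40 °C
Reagents that add atoms: none
Why: Proposed new method: acid chloride 21 is dehydrochlorinated to the alkoxy(alkyl)ketene 22 (C13=C16=O), the sulfinyl oxygen of 20 adds to C16 to give the O-sulfonio ketene hemiacetal enolate 23, a charge-accelerated [3,3]-sigmatropic shift (S–O broken, C13–C14 formed) gives thionium carboxylate 24, and the carboxylate closes onto the thionium carbon (C15–O formed). The closest known reaction type is the sigmatropic (additive Pummerer-type) γ-lactonisation of aryl vinyl sulfoxides with dichloroketene, which makes the same two bonds and passes sulfur chirality on to carbon; new here are a non-halogenated ketene and a quaternary stereocentre at the ketene-derived carbon. The lactone ring closes 5-exo-trig, the carboxylate oxygen attacking the exocyclic C15=S+ bond. C13 is controlled by the sulfur stereocentre through a chair-like six-membered transition state (S, O, C16, C13, C14, C15) with 4-methylphenyl pseudo-equatorial and the small ring oxygen O9 pseudo-axial, cis to the sulfonio-oxy group and opposed to the enolate oxygen, so the sulfoxide enantiomer is chosen to deliver C14 to the face of C13 that is syn to C10 (13R); C15 forms without control and is erased in step 16. The step needs face selectivity at C13 and capture of the ketene by the sulfoxide rather than by itself: the decalin cannot supply the first, since C8 and C10 flank C9 almost as mirror images (each with an equatorial methyl), so the reagent decides without a mismatch, and the second is helped by inductive activation of the ketene by O9, slow addition of base and excess 20.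

Step 16
Reactants: 25 (5S,6S,8R,9R,10R,13R)-6-acetoxy-9,13-epoxy-15-(4-methylphenylsulfanyl)labdan-16,15-olide
Product: 26 (5S,6S,8R,9R,10R,13R)-6-acetoxy-9,13-epoxylabdan-16,15-olide
Conditions: Raney Ni, EtOH, 23 °C
Reagents that add atoms: none
Why: Hydrogenolytic desulfurisation with Raney Ni should cleave both C–S bonds of the O,S-acetal, putting hydrogen on C15 and removing its uncontrolled stereocentre, while lactone, acetate and ethers are not reduced.

Compound list
1 | (R)-carvone, (5R)-2-methyl-5-(prop-1-en-2-yl)cyclohex-2-en-1-one | CC1=CC[C@H](CC1=O)C(C)=C | starting material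
2 | 4-iodobut-1-ene | C=CCCI | starting material
3 | (5R)-6-(but-3-en-1-yl)-2-methyl-5-(prop-1-en-2-yl)cyclohex-2-en-1-one (both C6 epimers) | C1C=C(C)C(=O)C(CCC=C)[C@@H]1C(C)=C | intermediate
4 | (5S,6R)-6-(but-3-en-1-yl)-2,6-dimethyl-5-(prop-1-en-2-yl)cyclohex-2-en-1-one (methyl trans to isopropenyl) | C1C=C(C)C(=O)[C@](C)(CCC=C)[C@@H]1C(C)=C | intermediate
5 | (4aS,8aR)-2,5,8a-trimethyl-4a,7,8,8a-tetrahydronaphthalen-1(4H)-one (cis-fused) | C1C=C(C)C(=O)[C@]2(C)CCC=C(C)[C@H]12 | intermediate
6 | hydrazide adduct of 5 formed in the flask: C4 bears CH3 and CH2–NH–NH–SO2-octyl (C4 epimers) | C1C=C(C)C(=O)[C@]2(C)CCCC(C)(CNNS(=O)(=O)CCCCCCCC)[C@H]12 | intermediate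
7 | (4aS,8aR)-2,5,5,8a-tetramethyl-4a,5,6,7,8,8a-hexahydronaphthalen-1(4H)-one | C1C=C(C)C(=O)[C@]2(C)CCCC(C)(C)[C@H]12 | intermediate
8 | tert-butyl(dimethyl){[(4aS,8aR)-2,5,5,8a-tetramethyl-4a,5,6,7,8,8a-hexahydronaphthalen-1-yl]oxy}silane | C1=CC(C)=C(O[Si](C)(C)C(C)(C)C)[C@]2(C)CCCC(C)(C)[C@H]12 | intermediate
9 | endoperoxide formed in the flask: O–O bridge from C6 to C9 on the convex face, C9 also bearing OTBS | O1[C@H]2C=C(C)[C@](O1)(O[Si](C)(C)C(C)(C)C)[C@]1(C)CCCC(C)(C)[C@H]21 | intermediate
10 | (4S,4aS,8aR)-4-hydroxy-2,5,5,8a-tetramethyl-4a,5,6,7,8,8a-hexahydronaphthalen-1(4H)-one | O[C@H]1C=C(C)C(=O)[C@]2(C)CCCC(C)(C)[C@H]12 | intermediate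
11 | (2R,4S,4aS,8aR)-4-hydroxy-2,5,5,8a-tetramethyloctahydronaphthalen-1(2H)-one | O[C@H]1C[C@@H](C)C(=O)[C@]2(C)CCCC(C)(C)[C@H]12 | intermediate
12 | (1S,3R,4aR,8aS)-3,4a,8,8-tetramethyl-4-methylidenedecahydronaphthalen-1-ol | O[C@H]1C[C@@H](C)C(=C)[C@]2(C)CCCC(C)(C)[C@H]12 | intermediate
13 | (5S,6S,8R,9R,10R)-9,11-epoxy-12,13,14,15,16-pentanorlabdan-6-ol (epoxide oxygen cis to the C10 methyl) | O[C@H]1C[C@@H](C)[C@]3(CO3)[C@]2(C)CCCC(C)(C)[C@H]12 | intermediate
14 | (5S,6S,8R,9R,10R)-14,15-dinorlabd-13(16)-ene-6,9-diol | O[C@H]1C[C@@H](C)[C@](O)(CCC=C)[C@]2(C)CCCC(C)(C)[C@H]12 | intermediate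
15 | (5S,6S,8R,9R,10R)-9-hydroxy-14,15-dinorlabd-13(16)-en-6-yl acetate | CC(=O)O[C@H]1C[C@@H](C)[C@](O)(CCC=C)[C@]2(C)CCCC(C)(C)[C@H]12 | intermediate
16 | (5S,6S,8R,9R,10R)-13,16-epoxy-9-hydroxy-14,15-dinorlabdan-6-yl acetate, formed in the flask (C13 epimers) | CC(=O)O[C@H]1C[C@@H](C)[C@](O)(CCC3CO3)[C@]2(C)CCCC(C)(C)[C@H]12 | intermediate
17 | (5S,6S,8R,9R,10R)-9,13-epoxy-16-hydroxy-14,15-dinorlabdan-6-yl acetate (C13 epimers) | CC(=O)O[C@H]1C[C@@H](C)[C@]2(CCC(CO)O2)[C@]2(C)CCCC(C)(C)[C@H]12 | intermediate
18 | (5S,6S,8R,9R,10R)-6-acetoxy-9,13-epoxy-14,15-dinorlabdan-16-oic acid (C13 epimers) | CC(=O)O[C@H]1C[C@@H](C)[C@]2(CCC(C(=O)O)O2)[C@]2(C)CCCC(C)(C)[C@H]12 | intermediate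
19 | menthyl 4-methylbenzenesulfinate (crystalline diastereomer, one enantiomer) | Cc1ccc(cc1)S(=O)OC1CC(C)CCC1C(C)C | starting material
20 | 1-(ethenylsulfinyl)-4-methylbenzene, 4-methylphenyl vinyl sulfoxide (19, 20 and the sulfur of 23 drawn without configuration) | Cc1ccc(cc1)S(=O)C=C | intermediate
21 | acid chloride of 18, formed in the flask | CC(=O)O[C@H]1C[C@@H](C)[C@]2(CCC(C(=O)Cl)O2)[C@]2(C)CCCC(C)(C)[C@H]12 | intermediate
22 | ketene formed in the flask, (5S,6S,8R,9R,10R)-6-acetoxy-9,13-epoxy-14,15-dinorlabd-13(16)-en-16-one | CC(=O)O[C@H]1C[C@@H](C)[C@]2(CCC(=C=O)O2)[C@]2(C)CCCC(C)(C)[C@H]12 | intermediate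
23 | zwitterionic O-sulfonio ketene hemiacetal enolate formed in the flask (sulfur configuration as in 20; sulfonio-oxy group cis to O9) | CC(=O)O[C@H]1C[C@@H](C)[C@]2(CCC(=C([O-])O[S+](C=C)c3ccc(C)cc3)O2)[C@]2(C)CCCC(C)(C)[C@H]12 | intermediate
24 | zwitterionic thionium carboxylate formed in the flask (13R) | CC(=O)O[C@H]1C[C@@H](C)[C@]2(CC[C@@](CC=[S+]c3ccc(C)cc3)(C([O-])=O)O2)[C@]2(C)CCCC(C)(C)[C@H]12 | intermediate
25 | (5S,6S,8R,9R,10R,13R)-6-acetoxy-9,13-epoxy-15-(4-methylphenylsulfanyl)labdan-16,15-olide (C15 epimers) | CC(=O)O[C@H]1C[C@@H](C)[C@]2(CC[C@]3(CC(Sc4ccc(C)cc4)OC3=O)O2)[C@]2(C)CCCC(C)(C)[C@H]12 | intermediate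
26 | (5S,6S,8R,9R,10R,13R)-6-acetoxy-9,13-epoxylabdan-16,15-olide | CC(=O)O[C@H]1C[C@@H](C)[C@]2(CC[C@]3(CCOC3=O)O2)[C@]2(C)CCCC(C)(C)[C@H]12 | target

Total step count: 16. Longest linear sequence: 15 steps (steps 1 to 13, then 15 and 16; step 14 is a one-step branch).

Steps most likely to fail

Step 15 (key step). What may go wrong: the alkoxy ketene may dimerise or be consumed by chloride or amine faster than the sulfoxide oxygen acylates it, or the chair preference and enolate geometry assumed for the sigmatropic shift may be weak, so that face selectivity at C13 erodes. The fallback replaces the sigmatropic lactonisation by classical enediolate alkylation and sets out from diol 14, leaving out the acetylation. Epoxidation and acid-catalysed cyclisation (mCPBA; then CSA) should give (5S,6S,8R,9R,10R)-9,13-epoxy-14,15-dinorlabdane-6,16-diol F1. Selective oxidation of the primary alcohol (TEMPO, PhI(OAc)2, MeCN/H2O) should give (5S,6S,8R,9R,10R)-9,13-epoxy-6-hydroxy-14,15-dinorlabdan-16-oic acid F2. Deprotonation with LiN(i-Pr)2 (3.3 equiv, THF, −78 → 0 °C), alkylation of the enediolate at C13 with ethylene oxide and acidic work-up should give the spirolactone as both C13 epimers, since the decalin exerts no bias. The 13R epimer, (5S,6S,8R,9R,10R,13R)-9,13-epoxy-6-hydroxylabdan-16,15-olide F3, is separated by chromatography. Acetylation (Ac2O, pyridine, DMAP) comes back to the route at target 26.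

Step 8. What may go wrong: betaine formation at the doubly flanked C9 carbonyl may be too slow, so that enolisation toward C8 and recovery of ketone dominate. The fallback is a Peterson olefination, that is addition of a small organometallic followed by elimination, and sets out from ketone 11. Me3SiCH2Li with CeCl3 (THF, −78 → 0 °C) should add to the carbonyl to give (5S,6S,8R,10R)-11-(trimethylsilyl)-12,13,14,15,16-pentanorlabdane-6,9-diol F4, whose C9 configuration is irrelevant. Elimination with KH (THF, 23 °C) comes back to the route at alkene 12.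

Step 6. What may go wrong: poor facial selectivity of the cycloaddition, or a competing ene reaction at the C8 methyl, would deliver oxygen to the wrong face of C6. The fallback is oxygenation followed by inversion and sets out from dienol ether 8. If the concave-face adduct prevails, the same conditions give the epimer (4R,4aS,8aR)-4-hydroxy-2,5,5,8a-tetramethyl-4a,5,6,7,8,8a-hexahydronaphthalen-1(4H)-one F5. Mitsunobu inversion with 4-nitrobenzoic acid (PPh3, DIAD, THF, 0 °C) should give (4S,4aS,8aR)-2,5,5,8a-tetramethyl-1-oxo-1,4,4a,5,6,7,8,8a-octahydronaphthalen-4-yl 4-nitrobenzoate F6. Methanolysis (K2CO3, MeOH) comes back to the route at hydroxy enone 10.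

Further compounds
F1 | step 15 | (5S,6S,8R,9R,10R)-9,13-epoxy-14,15-dinorlabdane-6,16-diol (C13 epimers) | O[C@H]1C[C@@H](C)[C@]2(CCC(CO)O2)[C@]2(C)CCCC(C)(C)[C@H]12
F2 | step 15 | (5S,6S,8R,9R,10R)-9,13-epoxy-6-hydroxy-14,15-dinorlabdan-16-oic acid (C13 epimers) | O[C@H]1C[C@@H](C)[C@]2(CCC(C(=O)O)O2)[C@]2(C)CCCC(C)(C)[C@H]12
F3 | step 15 | (5S,6S,8R,9R,10R,13R)-9,13-epoxy-6-hydroxylabdan-16,15-olide | O[C@H]1C[C@@H](C)[C@]2(CC[C@]3(CCOC3=O)O2)[C@]2(C)CCCC(C)(C)[C@H]12
F4 | step 8 | (5S,6S,8R,10R)-11-(trimethylsilyl)-12,13,14,15,16-pentanorlabdane-6,9-diol (C9 epimers) | O[C@H]1C[C@@H](C)C(O)(C[Si](C)(C)C)[C@]2(C)CCCC(C)(C)[C@H]12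
F5 | step 6 | (4R,4aS,8aR)-4-hydroxy-2,5,5,8a-tetramethyl-4a,5,6,7,8,8a-hexahydronaphthalen-1(4H)-one | O[C@@H]1C=C(C)C(=O)[C@]2(C)CCCC(C)(C)[C@H]12
F6 | step 6 | (4S,4aS,8aR)-2,5,5,8a-tetramethyl-1-oxo-1,4,4a,5,6,7,8,8a-octahydronaphthalen-4-yl 4-nitrobenzoate | O=C(O[C@H]1C=C(C)C(=O)[C@]2(C)CCCC(C)(C)[C@H]12)c1ccc(cc1)[N+](=O)[O-]
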